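Ring A (C1 ester carbon, C2 aryloxy carbon, C6 hydroxyl carbon) has three adjacent carbons bearing O, CO2Me and O–aryl. The route therefore cuts the diaryl ether O–C2 bond and the C1–carboxyl bond at once, across a C1–C2 aryne polarised by the C6 oxygen. In a single flask the hindered ring B phenoxide adds to C2 and the resulting C1 anion is carboxylated and methylated. The aryne precursor is an orcinol-derived 2-silylaryl triflate whose C6 oxygen already carries a 1,1-dimethylallyl group; the partner is the silyl-protected ring B phenol. A late Claisen shift, steered by the new ester, then delivers prenyl to C5.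

Key step: step 9

Remark: ring A is the benzoate ring with C1 (ester), C2 (aryloxy), C3 (H), C4 (methyl), C5 (prenyl) and C6 (hydroxyl), ring B is the dimethoxyphenyl ring, and substituent locants in the names of 18, 19 and 20 follow this labelling; orcinol is symmetric, so step 1 is a mono-etherification run in excess diol.

Step 1
Reactants: 1 orcinol (5-methylbenzene-1,3-diol); 2 3-chloro-3-methylbut-1-yne
Product: 3 3-methyl-5-(2-methylbut-3-yn-2-yloxy)phenol
Conditions: 1 (3 equiv), 2 (1 equiv), CuCl2·2H2O (1 mol %), DBU (1.3 equiv), MeCN, 0 °C → rt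
Reagents that add atoms: none
Why: Copper-catalysed propargylic etherification, in which DBU and catalytic divalent copper turn the tertiary propargylic chloride into a copper-bound electrophile that the phenoxide attacks at the tertiary carbon, while the threefold excess of the water-soluble diol should hold the reaction at the mono-ether.

Step 2
Reactants: 3 3-methyl-5-(2-methylbut-3-yn-2-yloxy)phenol
Product: 4 3-methyl-5-(2-methylbut-3-en-2-yloxy)phenol
Conditions: H2 (1 atm), Pd/CaCO3 poisoned with Pb(OAc)2, quinoline, EtOAc, rt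
Reagents that add atoms: none
Why: Lindlar semihydrogenation should stop at the vinyl group because the poisoned palladium surface binds the terminal alkyne far more strongly than the alkene, and it does not touch the aryl ether.

Step 3
Reactants: 4 3-methyl-5-(2-methylbut-3-en-2-yloxy)phenol
Product: 5 3-methyl-5-(2-methylbut-3-en-2-yloxy)phenyl N-isopropylcarbamate
Conditions: i-PrNCO (1.5 equiv), Et3N (0.2 equiv), CH2Cl2, rt
Reagents that add atoms: isopropyl isocyanate, CC(C)N=C=O
Why: Amine-catalysed addition of the phenol to the isocyanate (carbamoylation) installs a strong ortho-directing group that can later be removed with a secondary amine under mild conditions.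

Step 4
Reactants: 5 3-methyl-5-(2-methylbut-3-en-2-yloxy)phenyl N-isopropylcarbamate
Product: 9 5-methyl-3-(2-methylbut-3-en-2-yloxy)-2-(trimethylsilyl)phenyl N-isopropylcarbamate, via N-silyl carbamate 6 (not isolated), via aryllithium 7 (not isolated), via bis-silyl carbamate 8 (not isolated)
Conditions: TMEDA (1.1 equiv), TBSOTf (1.05 equiv), Et2O, 0 °C → rt; TMEDA (2 equiv), n-BuLi (2 equiv), −78 °C; Me3SiCl (3 equiv), −78 °C → rt; aq. NH4Cl
Reagents that add atoms: chlorotrimethylsilane, C[Si](C)(C)Cl; tert-butyldimethylsilyl triflate, CC(C)(C)[Si](C)(C)OS(=O)(=O)C(F)(F)F (its silyl group is carried only by 6 to 8 and is lost on work-up)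
Why: Directed ortho-metalation, in which in-flask N-silylation (TMEDA is present first, so the silyl triflate does not meet the tertiary allyl ether as a free Lewis acid) masks the N–H, the carbamate and ether oxygens together acidify the carbon between them, n-BuLi removes that proton at −78 °C where the anionic Fries shift is frozen, Me3SiCl quenches the aryllithium and the N–Si bond hydrolyses on work-up.

Step 5
Reactants: 9 5-methyl-3-(2-methylbut-3-en-2-yloxy)-2-(trimethylsilyl)phenyl N-isopropylcarbamate
Product: 11 5-methyl-3-(2-methylbut-3-en-2-yloxy)-2-(trimethylsilyl)phenyl trifluoromethanesulfonate, via silyl phenol 10 (not isolated)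
Conditions: Et2NH (1.3 equiv), DBU (1.5 equiv), MeCN, 40 °C; then PhNTf2 (1.5 equiv), rt
Reagents that add atoms: N-phenylbis(trifluoromethanesulfonimide), O=S(=O)(N(c1ccccc1)S(=O)(=O)C(F)(F)F)C(F)(F)F
Why: Amidine-induced elimination of the N–H carbamate to the phenoxide and isopropyl isocyanate (trapped by Et2NH as a urea), followed by O-triflation with the mild triflyl donor in the same flask, avoids the acid that would ionise the allyl ether or protodesilylate the ring.

Step 6
Reactants: 12 2,4-dimethoxyphenol
Product: 13 2-hydroxy-3,5-dimethoxybenzaldehyde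
Conditions: MgCl2 (1.5 equiv), Et3N (3.75 equiv), (CH2O)n (6.75 equiv), MeCN, reflux; aq. HCl work-up
Reagents that add atoms: paraformaldehyde (formaldehyde), C=O
Why: Magnesium-mediated ortho-formylation (Casnati–Skattebøl reaction), in which the magnesium phenoxide delivers formaldehyde to the only free ortho carbon and a second formaldehyde oxidises the benzylic alkoxide to the aldehyde.

Step 7
Reactants: 13 2-hydroxy-3,5-dimethoxybenzaldehyde
Product: 14 2-(hydroxymethyl)-4,6-dimethoxyphenol
Conditions: NaBH4, MeOH/THF, 0 °C; aq. NH4Cl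
Reagents that add atoms: none
Why: Borohydride reduction of the aryl aldehyde is chemoselective, and the neutral work-up keeps the electron-rich salicyl alcohol from ionising to an ortho-quinone methide.

Step 8
Reactants: 14 2-(hydroxymethyl)-4,6-dimethoxyphenol
Product: 15 2,4-dimethoxy-6-(triisopropylsilyloxymethyl)phenol
Conditions: i-Pr3SiCl (1.05 equiv), imidazole (2.2 equiv), CH2Cl2, 0 °C → rt
Reagents that add atoms: chlorotriisopropylsilane, CC(C)[Si](Cl)(C(C)C)C(C)C
Why: Chemoselective silylation, since the bulky chlorosilane should react at the unhindered primary benzylic hydroxyl while the phenol, flanked by two ortho substituents and hydrogen-bonded, stays free.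

Step 9
Reactants: 11 5-methyl-3-(2-methylbut-3-en-2-yloxy)-2-(trimethylsilyl)phenyl trifluoromethanesulfonate; 15 2,4-dimethoxy-6-(triisopropylsilyloxymethyl)phenol
Product: 18 methyl 2-[2,4-dimethoxy-6-(triisopropylsilyloxymethyl)phenoxy]-4-methyl-6-(2-methylbut-3-en-2-yloxy)benzoate, via potassium phenoxide 16 (not isolated), via potassium carboxylate 17 (not isolated)
Conditions: 15 (1.5 equiv), KH (1.6 equiv), THF, 0 °C → rt; 18-crown-6 (3 equiv), KF (3 equiv), CO2 (1 atm), 0 °C, 11 added over 6 h, → rt; then MeI (5 equiv), DMF, rt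
Reagents that add atoms: carbon dioxide, O=C=O; iodomethane, CI
Why: Proposed new method: fluoride attacks the trimethylsilyl group of 11 and triflate leaves, giving the 3-alkoxyaryne across C1–C2 of ring A; the crown-ether-separated phenoxide 16 adds at C2, the terminus remote from the inductively withdrawing C6 oxygen, so the carbanion develops at C1 between two oxygen-bearing carbons. That C1 anion, of the same type as a 2,6-dialkoxyphenyl anion, should be captured by dissolved CO2 to give carboxylate 17, which is O-methylated in the same flask. The closest known reaction types are the fluoride-induced three-component coupling of arynes with amines and CO2 to anthranilic acid derivatives and the regioselective O-arylation of phenoxides by 3-alkoxyarynes; the new element is an anionic oxygen nucleophile whose adduct is a free aryl anion. No ring is closed and no stereocentre is formed. The step needs regioselectivity (O–C2, not O–C1), secured by the C6 alkoxy group, and exclusive O-arylation, secured by the blocked ortho and para carbons of ring B. It also needs carboxylation to outrun protonation and attack on the pendant vinyl group, which is why the phenoxide is pre-formed with KH in THF (no O–H or acidic C–H, unlike acetonitrile or a carbonate base) and why 11 is added slowly under CO2.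

Step 10
Reactants: 18 methyl 2-[2,4-dimethoxy-6-(triisopropylsilyloxymethyl)phenoxy]-4-methyl-6-(2-methylbut-3-en-2-yloxy)benzoate
Product: 19 methyl 2-[2,4-dimethoxy-6-(triisopropylsilyloxymethyl)phenoxy]-6-hydroxy-4-methyl-5-(3-methylbut-2-en-1-yl)benzoate
Conditions: PhNEt2 (2 equiv), toluene (degassed), 120 °C, sealed tube
Reagents that add atoms: none
Why: Aromatic Claisen rearrangement ([3,3]-sigmatropic shift), in which the ester blocks C1 so the allyl terminus can only bond to C5, the allylic inversion turns 1,1-dimethylallyl into prenyl, tautomerisation releases the C6 phenol, and the amine additive suppresses acid-catalysed cyclisation to a chroman.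

Step 11
Reactants: 19 methyl 2-[2,4-dimethoxy-6-(triisopropylsilyloxymethyl)phenoxy]-6-hydroxy-4-methyl-5-(3-methylbut-2-en-1-yl)benzoate
Product: 20 methyl 2-[2-(hydroxymethyl)-4,6-dimethoxyphenoxy]-6-hydroxy-4-methyl-5-(3-methylbut-2-en-1-yl)benzoate (CNP0583011.0)
Conditions: Bu4NF (1.5 equiv), AcOH (1.5 equiv), THF, 0 °C → rt
Reagents that add atoms: none
Why: Fluoride-mediated desilylation of the primary silyl ether, buffered with acetic acid so that the benzylic alkoxide stays protonated and cannot attack the neighbouring methyl ester to form the eight-membered lactone.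

Compound list
1 | orcinol (5-methylbenzene-1,3-diol) | Cc1cc(O)cc(O)c1 | starting material
2 | 3-chloro-3-methylbut-1-yne | CC(C)(Cl)C#C | starting material
3 | 3-methyl-5-(2-methylbut-3-yn-2-yloxy)phenol | C#CC(C)(C)Oc1cc(C)cc(O)c1 | intermediate
4 | 3-methyl-5-(2-methylbut-3-en-2-yloxy)phenol | C=CC(C)(C)Oc1cc(C)cc(O)c1 | intermediate
5 | 3-methyl-5-(2-methylbut-3-en-2-yloxy)phenyl N-isopropylcarbamate | C=CC(C)(C)Oc1cc(C)cc(OC(=O)NC(C)C)c1 | intermediate
6 | 3-methyl-5-(2-methylbut-3-en-2-yloxy)phenyl N-(tert-butyldimethylsilyl)-N-isopropylcarbamate | C=CC(C)(C)Oc1cc(C)cc(OC(=O)N(C(C)C)[Si](C)(C)C(C)(C)C)c1 | intermediate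
7 | 2-lithio derivative of 6 (lithium on the ring carbon between the two oxygens) | [Li]c1c(OC(C)(C)C=C)cc(C)cc1OC(=O)N(C(C)C)[Si](C)(C)C(C)(C)C | intermediate
8 | 5-methyl-3-(2-methylbut-3-en-2-yloxy)-2-(trimethylsilyl)phenyl N-(tert-butyldimethylsilyl)-N-isopropylcarbamate | C=CC(C)(C)Oc1cc(C)cc(OC(=O)N(C(C)C)[Si](C)(C)C(C)(C)C)c1[Si](C)(C)C | intermediate
9 | 5-methyl-3-(2-methylbut-3-en-2-yloxy)-2-(trimethylsilyl)phenyl N-isopropylcarbamate | C=CC(C)(C)Oc1cc(C)cc(OC(=O)NC(C)C)c1[Si](C)(C)C | intermediate
10 | 5-methyl-3-(2-methylbut-3-en-2-yloxy)-2-(trimethylsilyl)phenol | C=CC(C)(C)Oc1cc(C)cc(O)c1[Si](C)(C)C | intermediate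
11 | 5-methyl-3-(2-methylbut-3-en-2-yloxy)-2-(trimethylsilyl)phenyl trifluoromethanesulfonate | C=CC(C)(C)Oc1cc(C)cc(OS(=O)(=O)C(F)(F)F)c1[Si](C)(C)C | intermediate
12 | 2,4-dimethoxyphenol | COc1ccc(O)c(OC)c1 | starting material
13 | 2-hydroxy-3,5-dimethoxybenzaldehyde | COc1cc(C=O)c(O)c(OC)c1 | intermediate
14 | 2-(hydroxymethyl)-4,6-dimethoxyphenol | COc1cc(CO)c(O)c(OC)c1 | intermediate
15 | 2,4-dimethoxy-6-(triisopropylsilyloxymethyl)phenol | COc1cc(CO[Si](C(C)C)(C(C)C)C(C)C)c(O)c(OC)c1 | intermediate
16 | potassium 2,4-dimethoxy-6-(triisopropylsilyloxymethyl)phenoxide | COc1cc(CO[Si](C(C)C)(C(C)C)C(C)C)c([O-])c(OC)c1.[K+] | intermediate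
17 | potassium 2-[2,4-dimethoxy-6-(triisopropylsilyloxymethyl)phenoxy]-4-methyl-6-(2-methylbut-3-en-2-yloxy)benzoate | C=CC(C)(C)Oc1cc(C)cc(Oc2c(CO[Si](C(C)C)(C(C)C)C(C)C)cc(OC)cc2OC)c1C(=O)[O-].[K+] | intermediate
18 | methyl 2-[2,4-dimethoxy-6-(triisopropylsilyloxymethyl)phenoxy]-4-methyl-6-(2-methylbut-3-en-2-yloxy)benzoate | C=CC(C)(C)Oc1cc(C)cc(Oc2c(CO[Si](C(C)C)(C(C)C)C(C)C)cc(OC)cc2OC)c1C(=O)OC | intermediate
19 | methyl 2-[2,4-dimethoxy-6-(triisopropylsilyloxymethyl)phenoxy]-6-hydroxy-4-methyl-5-(3-methylbut-2-en-1-yl)benzoate | COC(=O)c1c(Oc2c(CO[Si](C(C)C)(C(C)C)C(C)C)cc(OC)cc2OC)cc(C)c(CC=C(C)C)c1O | intermediate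
20 | methyl 2-[2-(hydroxymethyl)-4,6-dimethoxyphenoxy]-6-hydroxy-4-methyl-5-(3-methylbut-2-en-1-yl)benzoate (no stereocentres) | COC(=O)c1c(Oc2c(CO)cc(OC)cc2OC)cc(C)c(CC=C(C)C)c1O | target

Total step count: 11 (steps 1 to 5 for the aryne precursor, steps 6 to 8 for the phenol, steps 9 to 11 to the target).
Longest linear sequence: 8 steps (1, 2, 3, 4, 5, 9, 10, 11).

Steps most likely to fail

Step 9. The C1 aryl anion may be protonated before it meets CO2, or the phenoxide may be held back as its carbonate, so that the diaryl ether forms without the carboxyl group or not at all. The fallback replaces the aryne by two nucleophilic aromatic substitutions on a symmetric electrophile and sets out from phenol 15. Its potassium salt (K2CO3, DMF, rt to 50 °C) should displace one fluoride of commercial 2,6-difluoro-4-methylbenzaldehyde F1 to give 2-[2,4-dimethoxy-6-(triisopropylsilyloxymethyl)phenoxy]-6-fluoro-4-methylbenzaldehyde F2; the first aryloxy group deactivates the ring enough to stop at mono-substitution. Potassium 2-methylbut-3-en-2-olate (from the alcohol and KH, THF, 0 °C to rt) should then displace the second, aldehyde-activated fluoride to give 2-[2,4-dimethoxy-6-(triisopropylsilyloxymethyl)phenoxy]-4-methyl-6-(2-methylbut-3-en-2-yloxy)benzaldehyde F3. Pinnick oxidation (NaClO2, NaH2PO4, 2-methylbut-2-ene, t-BuOH/H2O) should give 2-[2,4-dimethoxy-6-(triisopropylsilyloxymethyl)phenoxy]-4-methyl-6-(2-methylbut-3-en-2-yloxy)benzoic acid F4. K2CO3 in DMF converts this acid into carboxylate 17, where the fallback rejoins the route, and MeI then gives 18.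

Step 4. The silyl triflate may ionise the tertiary allyl ether, or incomplete N-silylation may lead to expulsion of isocyanate on lithiation. The fallback uses a fully N-substituted carbamate that needs neither N-protection nor a Lewis acid, and sets out from phenol 4. Et2NCOCl with NaH in THF should give 3-methyl-5-(2-methylbut-3-en-2-yloxy)phenyl N,N-diethylcarbamate F5. Ortho-lithiation with s-BuLi/TMEDA in THF at −78 °C and a Me3SiCl quench should give 5-methyl-3-(2-methylbut-3-en-2-yloxy)-2-(trimethylsilyl)phenyl N,N-diethylcarbamate F6. Reductive cleavage of the carbamate with LiAlH4 in THF (0 °C to rt, basic work-up) should release silyl phenol 10, where the fallback rejoins the route; 10 is then triflated with PhNTf2 and Et3N in CH2Cl2 to give 11.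

Step 10. Heat or trace acid may split off the dimethylallyl group as isoprene, or the new prenyl phenol may cyclise onto its own alkene. The fallback gives up the sigmatropic shift and sets out from 18. Deallylation with catalytic Pd(PPh3)4 (zerovalent palladium) and morpholine in THF at rt should give methyl 2-[2,4-dimethoxy-6-(triisopropylsilyloxymethyl)phenoxy]-6-hydroxy-4-methylbenzoate F7. Ortho C-prenylation of its sodium phenoxide (NaH, toluene, 1-bromo-3-methylbut-2-ene, rt) should then give 19, where the fallback rejoins the route; the non-polar medium favours C- over O-alkylation, C1 is blocked and the para carbon is hindered, so C5 is the expected site.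

Further compounds
F1 | step 9 | 2,6-difluoro-4-methylbenzaldehyde | Cc1cc(F)c(C=O)c(F)c1
F2 | step 9 | 2-[2,4-dimethoxy-6-(triisopropylsilyloxymethyl)phenoxy]-6-fluoro-4-methylbenzaldehyde | COc1cc(CO[Si](C(C)C)(C(C)C)C(C)C)c(Oc2cc(C)cc(F)c2C=O)c(OC)c1
F3 | step 9 | 2-[2,4-dimethoxy-6-(triisopropylsilyloxymethyl)phenoxy]-4-methyl-6-(2-methylbut-3-en-2-yloxy)benzaldehyde | C=CC(C)(C)Oc1cc(C)cc(Oc2c(CO[Si](C(C)C)(C(C)C)C(C)C)cc(OC)cc2OC)c1C=O
F4 | step 9 | 2-[2,4-dimethoxy-6-(triisopropylsilyloxymethyl)phenoxy]-4-methyl-6-(2-methylbut-3-en-2-yloxy)benzoic acid | C=CC(C)(C)Oc1cc(C)cc(Oc2c(CO[Si](C(C)C)(C(C)C)C(C)C)cc(OC)cc2OC)c1C(=O)O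
F5 | step 4 | 3-methyl-5-(2-methylbut-3-en-2-yloxy)phenyl N,N-diethylcarbamate | C=CC(C)(C)Oc1cc(C)cc(OC(=O)N(CC)CC)c1
F6 | step 4 | 5-methyl-3-(2-methylbut-3-en-2-yloxy)-2-(trimethylsilyl)phenyl N,N-diethylcarbamate | C=CC(C)(C)Oc1cc(C)cc(OC(=O)N(CC)CC)c1[Si](C)(C)C
F7 | step 10 | methyl 2-[2,4-dimethoxy-6-(triisopropylsilyloxymethyl)phenoxy]-6-hydroxy-4-methylbenzoate | COC(=O)c1c(O)cc(C)cc1Oc1c(CO[Si](C(C)C)(C(C)C)C(C)C)cc(OC)cc1OC
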